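**Retrosynthetic overview**
- The C8 senecioyl group is disconnected last (Friedel–Crafts C-acylation of the debenzylated flavanone). The C6 methylene is traced back to a C6 formyl carbon joined to the pyranone by reductive Knoevenagel alkylation.
- The flavanone is opened at C4–C4a: intramolecular Friedel–Crafts acylation of an (S)-3-aryloxy-3-phenylpropanoic acid. That acid comes from a Mitsunobu etherification (inversion) of 2,6-bis(benzyloxy)-4-hydroxybenzaldehyde with ethyl (R)-3-hydroxy-3-phenylpropanoate.
- Feature used: on ring A, O1 is para to C6, the carbon that carries the CH2 link to the pyranone. An aryl ether bearing only the C6 formyl carbon and two identical benzyloxy groups is mirror-symmetric through O1 and C6, so its two ortho carbons (future C4a and C8) are equivalent and ring closure can give only one flavanone. The oxygen para to the formyl group is the only free hydroxyl at the Mitsunobu stage, so it alone becomes O1.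
- The 6-ethyl-4-hydroxy-5-methyl-2-pyranone comes from pentan-3-one through its silyl enol ether and malonyl dichloride.
- Ring order: ring A is bought; the flavanone pyranone ring (O1, C2, C3, C4, C4a, C8a) is closed in step 4; the 2-pyranone ring is closed in step 6 on a separate branch; the two halves are joined in step 7.

Key step: step 4

Assumption: flavanone numbering (O1, C2, C3, C4, C4a, C5–C8, C8a) is used for ring positions throughout; the E/Z mixture of silyl enol ether 10 and the enolisable centre of 12 are immaterial because both vanish in pyranone 13.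

**Step 1**
Reactants: 1 3,5-bis(benzyloxy)phenol
Product: 3 2,6-bis(benzyloxy)-4-hydroxybenzaldehyde, via aryl iminium chloride 2 (not isolated)
Conditions: POCl3, DMF, MeCN, 0 °C → rt; then H2O, rt; the symmetric para isomer is separated from the ortho-hydroxy isomer by crystallisation or chromatography
Reagents that add atoms: N,N-dimethylformamide, CN(C)C=O; water, O
Why: Vilsmeier–Haack formylation of an electron-rich phenol, expected by analogy with 3,5-dimethoxyphenol to go mainly at the carbon para to the hydroxyl and flanked by the two benzyloxy groups, so that the Mitsunobu step meets a single free hydroxyl.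

**Step 2**
Reactants: 3 2,6-bis(benzyloxy)-4-hydroxybenzaldehyde; 4 ethyl (3R)-3-hydroxy-3-phenylpropanoate
Product: 5 ethyl (3S)-3-[3,5-bis(benzyloxy)-4-formylphenoxy]-3-phenylpropanoate
Conditions: PPh3, DIAD, toluene, 0 °C → rt
Reagents that add atoms: none
Why: Mitsunobu etherification in which the acidic para-formyl phenol displaces the benzylic alkoxyphosphonium by SN2 with inversion (R → S), which sets the future C2 stereocentre, while the acidic pronucleophile and low temperature should hold back elimination to ethyl cinnamate.

**Step 3**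
Reactants: 5 ethyl (3S)-3-[3,5-bis(benzyloxy)-4-formylphenoxy]-3-phenylpropanoate
Product: 6 (3S)-3-[3,5-bis(benzyloxy)-4-formylphenoxy]-3-phenylpropanoic acid
Conditions: LiOH·H2O, THF–H2O, 0 °C; then cold 1 M HCl to pH 3–4
Reagents that add atoms: lithium hydroxide, [Li+].[OH-]
Why: Ester saponification in which hydroxide adds to the ester carbonyl faster than it removes an α-proton at 0 °C, so the β-aryloxy group should not be eliminated and the stereocentre, which is not α to the carbonyl, is untouched.

**Step 4**
Reactants: 6 (3S)-3-[3,5-bis(benzyloxy)-4-formylphenoxy]-3-phenylpropanoic acid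
Product: 8 (2S)-5,7-bis(benzyloxy)-4-oxo-2-phenylchromane-6-carbaldehyde, via acid chloride 7 (not isolated)
Conditions: (COCl)2, DMF (cat.), CH2Cl2, 0 °C; then SnCl4 (2.5 equiv), CH2Cl2, −78 → −20 °C
Reagents that add atoms: none
Why: Oxalyl chloride with catalytic DMF converts the acid into acid chloride 7, which SnCl4 activates to an acylium ion (or its tight complex) that attacks the ring carbon ortho to the ether oxygen and flanked by a benzyloxy group, and proton loss from the arenium ion forms C4–C4a. The closest known reaction type is the intramolecular Friedel–Crafts acylation of 3-aryloxypropanoic and 3-aryloxy-3-phenylpropanoic acids to chroman-4-ones and flavanones. The pyranone ring (O1, C2, C3, C4, C4a, C8a) closes in a 6-exo sense, the arene carbon adding to the acyl carbon whose C=O stays outside the ring. No stereocentre is formed; C2 was set in step 2 and no bond to it is made or broken, so it should stay S. Regioselectivity needs no control because the aryl ring of 6 is mirror-symmetric through the ether oxygen and the formyl carbon, so both ortho carbons are identical and only the 6-formyl flavanone can form, and the attacked carbon is meta to the formyl group and keeps ortho, ortho and para oxygen donation. The selectivity that matters is acylation over ionisation or elimination at the benzylic C2–O bond, which the low temperature, the moderate Lewis acid and the electron-poor acyl group β to C2 (disfavouring a benzylic cation) should secure.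

**Step 5**
Reactants: 9 pentan-3-one
Product: 10 trimethyl(pent-2-en-3-yloxy)silane (E/Z mixture)
Conditions: TMSOTf, Et3N, Et2O, 0 °C → rt; distillation
Reagents that add atoms: trimethylsilyl trifluoromethanesulfonate, C[Si](C)(C)OS(=O)(=O)C(F)(F)F
Why: Silyl enol ether formation by soft enolisation of a symmetrical ketone, which can give only one regioisomer.

**Step 6**
Reactants: 10 trimethyl(pent-2-en-3-yloxy)silane; 11 malonyl dichloride
Product: 13 6-ethyl-4-hydroxy-5-methyl-2H-pyran-2-one, via keto acid chloride 12 (not isolated)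
Conditions: Et2O, −78 °C → rt
Reagents that add atoms: none
Why: Known acylation of silyl enol ethers with malonyl dichloride to 4-hydroxy-2-pyranones: C-acylation gives the β-diketo acid chloride, whose enol oxygen on the ethyl-bearing carbon lactonises onto the second acid chloride.

**Step 7**
Reactants: 8 (2S)-5,7-bis(benzyloxy)-4-oxo-2-phenylchromane-6-carbaldehyde; 13 6-ethyl-4-hydroxy-5-methyl-2H-pyran-2-one
Product: 15 (2S)-5,7-bis(benzyloxy)-6-[(6-ethyl-4-hydroxy-5-methyl-2-oxo-2H-pyran-3-yl)methyl]-2-phenylchroman-4-one, via 3-arylidene pyran-2,4-dione 14 (not isolated)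
Conditions: Hantzsch ester (diethyl 2,6-dimethyl-1,4-dihydropyridine-3,5-dicarboxylate, 1.2 equiv), L-proline (20 mol%), CH2Cl2, rt → 40 °C
Reagents that add atoms: none
Why: Three-component reductive Knoevenagel alkylation, known for 4-hydroxycoumarins and 4-hydroxy-2-pyranones, in which amine-catalysed condensation at pyranone C3 gives the arylidene dione and hydride transfer from the Hantzsch ester reduces it before a second pyranone can add, under conditions too weakly basic to open the flavanone.

**Step 8**
Reactants: 15 (2S)-5,7-bis(benzyloxy)-6-[(6-ethyl-4-hydroxy-5-methyl-2-oxo-2H-pyran-3-yl)methyl]-2-phenylchroman-4-one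
Product: 16 (2S)-6-[(6-ethyl-4-hydroxy-5-methyl-2-oxo-2H-pyran-3-yl)methyl]-5,7-dihydroxy-2-phenylchroman-4-one
Conditions: H2 (1 atm), 10% Pd/C, EtOAc–MeOH, rt, stopped after uptake of two equivalents
Reagents that add atoms: none
Why: Hydrogenolysis of aryl benzyl ethers, done before the senecioyl alkene is present and expected to be much faster than cleavage of the cyclic benzylic C2–O1 bond or reduction of the pyranone and aryl ketone.

**Step 9**
Reactants: 16 (2S)-6-[(6-ethyl-4-hydroxy-5-methyl-2-oxo-2H-pyran-3-yl)methyl]-5,7-dihydroxy-2-phenylchroman-4-one; 17 3-methylbut-2-enoyl chloride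
Product: 18 (2S)-6-[(6-ethyl-4-hydroxy-5-methyl-2-oxo-2H-pyran-3-yl)methyl]-5,7-dihydroxy-8-(3-methylbut-2-enoyl)-2-phenylchroman-4-one (target)
Conditions: AlCl3 (5 equiv), CH2Cl2–MeNO2, 0 °C → rt; quench into ice-cold 1 M HCl, no basic wash
Reagents that add atoms: none
Why: Friedel–Crafts C-acylation of an acylphloroglucinol-type ring with an α,β-unsaturated acyl chloride (known for 5,7-dihydroxybenzopyranones) at C8, the only unsubstituted ring-A carbon, ortho to O7 and para to O5, where aluminium binding of O7 and the new carbonyl should keep O7 turned away from the enone until the cold quench.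

**Compound list**
1 | 3,5-bis(benzyloxy)phenol | Oc1cc(OCc2ccccc2)cc(OCc2ccccc2)c1 | starting material
2 | [2,6-bis(benzyloxy)-4-hydroxyphenyl]methylidene(dimethyl)iminium chloride | C[N+](C)=Cc1c(OCc2ccccc2)cc(O)cc1OCc1ccccc1.[Cl-] | intermediate (not isolated)
3 | 2,6-bis(benzyloxy)-4-hydroxybenzaldehyde | O=Cc1c(OCc2ccccc2)cc(O)cc1OCc1ccccc1 | intermediate
4 | ethyl (3R)-3-hydroxy-3-phenylpropanoate | CCOC(=O)C[C@@H](O)c1ccccc1 | starting material
5 | ethyl (3S)-3-[3,5-bis(benzyloxy)-4-formylphenoxy]-3-phenylpropanoate | CCOC(=O)C[C@@H](c1ccccc1)Oc1cc(OCc2ccccc2)c(C=O)c(OCc2ccccc2)c1 | intermediate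
6 | (3S)-3-[3,5-bis(benzyloxy)-4-formylphenoxy]-3-phenylpropanoic acid | O=C(O)C[C@@H](c1ccccc1)Oc1cc(OCc2ccccc2)c(C=O)c(OCc2ccccc2)c1 | intermediate
7 | (3S)-3-[3,5-bis(benzyloxy)-4-formylphenoxy]-3-phenylpropanoyl chloride | O=C(Cl)C[C@@H](c1ccccc1)Oc1cc(OCc2ccccc2)c(C=O)c(OCc2ccccc2)c1 | intermediate (not isolated)
8 | (2S)-5,7-bis(benzyloxy)-4-oxo-2-phenylchromane-6-carbaldehyde | O=Cc1c(OCc2ccccc2)cc2c(c1OCc1ccccc1)C(=O)C[C@@H](c1ccccc1)O2 | intermediate
9 | pentan-3-one | CCC(=O)CC | starting material
10 | trimethyl(pent-2-en-3-yloxy)silane (E/Z mixture) | CC=C(CC)O[Si](C)(C)C | intermediate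
11 | malonyl dichloride (propanedioyl dichloride) | O=C(Cl)CC(=O)Cl | starting material
12 | 4-methyl-3,5-dioxoheptanoyl chloride (racemic, enolisable) | CCC(=O)C(C)C(=O)CC(=O)Cl | intermediate (not isolated)
13 | 6-ethyl-4-hydroxy-5-methyl-2H-pyran-2-one | CCc1oc(=O)cc(O)c1C | intermediate
14 | (2S)-5,7-bis(benzyloxy)-6-[(6-ethyl-5-methyl-2,4-dioxo-2H-pyran-3(4H)-ylidene)methyl]-2-phenylchroman-4-one (alkene geometry undefined) | CCC1=C(C)C(=O)C(=Cc2c(OCc3ccccc3)cc3c(c2OCc2ccccc2)C(=O)C[C@@H](c2ccccc2)O3)C(=O)O1 | intermediate (not isolated)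
15 | (2S)-5,7-bis(benzyloxy)-6-[(6-ethyl-4-hydroxy-5-methyl-2-oxo-2H-pyran-3-yl)methyl]-2-phenylchroman-4-one | CCc1oc(=O)c(Cc2c(OCc3ccccc3)cc3c(c2OCc2ccccc2)C(=O)C[C@@H](c2ccccc2)O3)c(O)c1C | intermediate
16 | (2S)-6-[(6-ethyl-4-hydroxy-5-methyl-2-oxo-2H-pyran-3-yl)methyl]-5,7-dihydroxy-2-phenylchroman-4-one | CCc1oc(=O)c(Cc2c(O)cc3c(c2O)C(=O)C[C@@H](c2ccccc2)O3)c(O)c1C | intermediate
17 | 3-methylbut-2-enoyl chloride | CC(C)=CC(=O)Cl | starting material
18 | (2S)-6-[(6-ethyl-4-hydroxy-5-methyl-2-oxo-2H-pyran-3-yl)methyl]-5,7-dihydroxy-8-(3-methylbut-2-enoyl)-2-phenylchroman-4-one | CCc1oc(=O)c(Cc2c(O)c(C(=O)C=C(C)C)c3c(c2O)C(=O)C[C@@H](c2ccccc2)O3)c(O)c1C | target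

**Totals**
Total step count: 9. Longest linear sequence: 7 steps (steps 1, 2, 3, 4, 7, 8, 9); the pyranone branch (steps 5 and 6) joins at step 7.

**Steps most likely to fail**

Step 9. Three processes threaten it. The 7-oxygen may add to the new enone in a conjugate sense and close a dimethylchromanone ring if the mixture warms or the aluminium chelate is broken under non-neutral conditions. The phenol and pyranone hydroxyls may be O-acylated in place of C8. The Lewis acid may open the O1–C2 bond and let it reclose through the other phenol, which would erode the C2 configuration and exchange the C6 and C8 substituents. The fallback sets out from 16 and avoids Lewis acid altogether. Iodination at C8 with N-iodosuccinimide (1.0 equiv, MeCN, 0 °C) should give (2S)-6-[(6-ethyl-4-hydroxy-5-methyl-2-oxo-2H-pyran-3-yl)methyl]-5,7-dihydroxy-8-iodo-2-phenylchroman-4-one F1. A carbonylative Stille coupling of this iodide with tributyl(2-methylprop-1-en-1-yl)stannane under CO (1 atm) with Pd(PPh3)4 (zerovalent palladium) in dioxane at 70 °C, with no added base, should then insert the carbonyl and the 2-methylpropenyl group and return to the route at 18.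

Step 4. SnCl4 bound at the formyl oxygen may lower the nucleophilicity of the ring so far that acylation stalls. The same coordination makes the aryloxide a better leaving group, so ionisation or elimination at the benzylic C2–O bond (loss of the phenol, racemisation) may overtake ring closure. A benzyl ether ortho to a carbonyl may also be cleaved by the Lewis acid. The fallback sets out from 5 and forms the same C4–C4a bond by an anionic Parham cyclisation. Monobromination with N-bromosuccinimide (MeCN, 0 °C) at either of the two equivalent carbons ortho to the ether oxygen should give ethyl (3S)-3-[3,5-bis(benzyloxy)-2-bromo-4-formylphenoxy]-3-phenylpropanoate F2. The aldehyde is then masked with ethylene glycol and pyridinium tosylate (toluene, water separator) as ethyl (3S)-3-[3,5-bis(benzyloxy)-2-bromo-4-(1,3-dioxolan-2-yl)phenoxy]-3-phenylpropanoate F3. The ester is converted with MeNH(OMe)·HCl and i-PrMgCl (THF, −20 °C) into (3S)-3-[3,5-bis(benzyloxy)-2-bromo-4-(1,3-dioxolan-2-yl)phenoxy]-N-methoxy-N-methyl-3-phenylpropanamide F4. Bromine–lithium exchange with n-BuLi (THF, −100 °C) and attack of the aryllithium on the amide should close the ring to (2S)-5,7-bis(benzyloxy)-6-(1,3-dioxolan-2-yl)-2-phenylchroman-4-one F5. Hydrolysis of the acetal with dilute aqueous HCl in THF at rt brings the route back at 8.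

Step 7. Iminium formation and condensation may be slow at an aldehyde flanked by two benzyloxy groups and conjugated to three oxygens. A second pyranone may add to the alkylidene before hydride transfer. Prolonged exposure to the amine may start to open the flavanone. The fallback sets out from 8 and makes the same C–C bond by cation chemistry. Chemoselective reduction of the aldehyde with NaBH4 (0.5 equiv, THF–MeOH, −20 °C; the hindered aryl ketone is slower) should give (2S)-5,7-bis(benzyloxy)-6-(hydroxymethyl)-2-phenylchroman-4-one F6. Acid-catalysed dehydrative alkylation of pyranone 13 at C3 with this benzylic alcohol (TsOH·H2O, 10 mol%, MeCN, 50 °C), through the oxygen-stabilised benzylic cation, returns to the route at 15.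

**Further compounds**
F1 | step 9 | (2S)-6-[(6-ethyl-4-hydroxy-5-methyl-2-oxo-2H-pyran-3-yl)methyl]-5,7-dihydroxy-8-iodo-2-phenylchroman-4-one | CCc1oc(=O)c(Cc2c(O)c(I)c3c(c2O)C(=O)C[C@@H](c2ccccc2)O3)c(O)c1C
F2 | step 4 | ethyl (3S)-3-[3,5-bis(benzyloxy)-2-bromo-4-formylphenoxy]-3-phenylpropanoate | CCOC(=O)C[C@@H](c1ccccc1)Oc1cc(OCc2ccccc2)c(C=O)c(OCc2ccccc2)c1Br
F3 | step 4 | ethyl (3S)-3-[3,5-bis(benzyloxy)-2-bromo-4-(1,3-dioxolan-2-yl)phenoxy]-3-phenylpropanoate | CCOC(=O)C[C@@H](c1ccccc1)Oc1cc(OCc2ccccc2)c(C2OCCO2)c(OCc2ccccc2)c1Br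
F4 | step 4 | (3S)-3-[3,5-bis(benzyloxy)-2-bromo-4-(1,3-dioxolan-2-yl)phenoxy]-N-methoxy-N-methyl-3-phenylpropanamide | CON(C)C(=O)C[C@@H](c1ccccc1)Oc1cc(OCc2ccccc2)c(C2OCCO2)c(OCc2ccccc2)c1Br
F5 | step 4 | (2S)-5,7-bis(benzyloxy)-6-(1,3-dioxolan-2-yl)-2-phenylchroman-4-one | O=C1C[C@@H](c2ccccc2)Oc2cc(OCc3ccccc3)c(C3OCCO3)c(OCc3ccccc3)c21
F6 | step 7 | (2S)-5,7-bis(benzyloxy)-6-(hydroxymethyl)-2-phenylchroman-4-one | OCc1c(OCc2ccccc2)cc2c(c1OCc1ccccc1)C(=O)C[C@@H](c1ccccc1)O2
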